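The route rests on disconnecting the dihydropyran ring (ring B) at its benzylic C4–C4a bond, with C3 at the ketone level. The precursor is a flat, acyclic aryl 1,1-dimethylpropargyl ether of paeonol. Gold-catalysed N-oxide oxidation converts its terminal alkyne carbon (future C4, by nature a nucleophilic ketone α-carbon) into an electrophilic α-oxo gold carbene, which the arene captures at C4a: one operation forges C4–C4a, closes ring B and installs the C3 oxygen. The step exploits C4a lying between the oxygen-bearing carbons C5 (OMe) and C8a (O1), meta to the C8 acyl group, as the only free ortho site. Corey–Bakshi–Shibata reduction then sets (S)-C3, and a Claisen–Schmidt condensation completes the chalcone.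

Key step: step 2

Remark: chroman numbering is used throughout (O1, C2 with the two methyl groups, C3 carbinol, C4 methylene, C4a, C5 methoxy-bearing, C8 acyl-bearing, C8a), and the stereocentre C3 of the target is read from the SMILES as (S).

Step 1
Reactants: 1 paeonol [1-(2-hydroxy-4-methoxyphenyl)ethan-1-one]; 2 3-chloro-3-methylbut-1-yne
Product: 3 aryl propargyl ether 1-[4-methoxy-2-(2-methylbut-3-yn-2-yloxy)phenyl]ethan-1-one
Conditions: 2 (1.5 equiv), CuCl2·2H2O (1 mol %), DBU (1.6 equiv), MeCN, 0 °C to rt
Reagents that add atoms: none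
Why: Copper-catalysed propargylic etherification of a phenol, in which DBU deprotonates the acidic, hydrogen-bonded phenol and the copper-activated tertiary propargylic chloride is captured by the phenoxide oxygen at the tertiary carbon, so the O1–C2(CH3)2 unit is in place before any C–C bond is made.

Step 2
Reactants: 3 aryl propargyl ether
Product: 5 diketone 8-acetyl-5-methoxy-2,2-dimethylchroman-3-one, via α-oxo gold carbene 4 (not isolated)
Conditions: (Me4tBuXPhos)AuNTf2 (5 mol %) [Me4tBuXPhos = di-tert-butyl(2',4',6'-triisopropyl-3,4,5,6-tetramethylbiphenyl-2-yl)phosphine, NTf2 = bis(trifluoromethylsulfonyl)imide], 2,6-dichloropyridine N-oxide (1.3 equiv), 4 Å molecular sieves, 1,2-dichloroethane, rt, slow addition of 3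
Reagents that add atoms: 2,6-dichloropyridine N-oxide, [O-][n+]1c(Cl)cccc1Cl
Why: Cationic monovalent gold π-activates the terminal alkyne of 3, the N-oxide oxygen adds to the internal alkyne carbon and N–O cleavage expels 2,6-dichloropyridine to leave α-oxo gold carbene 4, in which the former terminal carbon (future C4) has become an electrophile although it is the α-carbon of the new C3 ketone. The arene then attacks this carbon through C4a in a Friedel–Crafts manner, and proton loss followed by protodeauration should give chroman-3-one 5. The closest known reaction type is the gold-catalysed N-oxide oxidation of aryl propargyl ethers to chroman-3-ones. Ring B closes as a six-membered ring by formal 6-exo-trig attack of the arene on the exocyclic Au=C unit, and no stereocentre is formed. The step needs oxygen transfer to outrun direct 6-endo-dig hydroarylation and arene capture to outrun a second oxidation of the carbene, which the bulky biaryl phosphine and the hindered, electron-poor N-oxide should secure. In the substrate the acetyl group blocks the other ortho position, C4a lies between two oxygen-bearing carbons and meta to the acetyl group, and the gem-dimethyl group at C2 favours the folded conformer (Thorpe–Ingold effect).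

Step 3
Reactants: 5 diketone
Product: 7 keto alcohol 1-[(3S)-3-hydroxy-5-methoxy-2,2-dimethyl-3,4-dihydro-2H-chromen-8-yl]ethan-1-one, via catechol borate ester 6 (not isolated)
Conditions: (R)-2-methyl-CBS-oxazaborolidine [(R)-1-methyl-3,3-diphenyltetrahydro-1H,3H-pyrrolo[1,2-c][1,3,2]oxazaborole] (20 mol %), catecholborane (1.1 equiv), toluene, −78 to −40 °C; then MeOH, aq. NaOH work-up
Reagents that add atoms: none
Why: Corey–Bakshi–Shibata reduction, in which the C3 carbonyl, flanked by the quaternary C2 (large) and the C4 methylene (small), binds the (R)-oxazaborolidine anti to C2 so that hydride is delivered to the face that gives the (S)-carbinol, while the C8 acetyl group, deactivated by its ortho and para oxygen donors, should be left untouched by one equivalent of catecholborane at low temperature.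

Step 4
Reactants: 7 keto alcohol; 8 4-hydroxybenzaldehyde
Product: 10 target (2E)-1-[(3S)-3-hydroxy-5-methoxy-2,2-dimethyl-3,4-dihydro-2H-chromen-8-yl]-3-(4-hydroxyphenyl)prop-2-en-1-one, via β-hydroxy ketone aldol adduct 9 (not isolated)
Conditions: 8 (1.2 equiv), KOH (50% aq., 10 equiv), EtOH, rt to 50 °C; then 1 M HCl to pH 5
Reagents that add atoms: none
Why: Claisen–Schmidt condensation, in which the methyl ketone enolate of 7 adds to aldehyde 8 and aldol 9 dehydrates by E1cB to the conjugated, thermodynamically preferred (E)-enone, the C3 stereocentre being remote from any acidic position and therefore untouched.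

Compound list
1 | paeonol, 1-(2-hydroxy-4-methoxyphenyl)ethan-1-one | COc1ccc(C(C)=O)c(O)c1 | starting material
2 | 3-chloro-3-methylbut-1-yne | CC(C)(Cl)C#C | starting material
3 | 1-[4-methoxy-2-(2-methylbut-3-yn-2-yloxy)phenyl]ethan-1-one | COc1ccc(C(C)=O)c(OC(C)(C)C#C)c1 | intermediate
4 | α-oxo gold carbene, [3-(2-acetyl-5-methoxyphenoxy)-3-methyl-2-oxobutylidene](Me4tBuXPhos)gold bis(trifluoromethylsulfonyl)imide | COc1ccc(C(C)=O)c(OC(C)(C)C(=O)C=[Au][P+](C(C)(C)C)(C(C)(C)C)c2c(C)c(C)c(C)c(C)c2-c2c(C(C)C)cc(C(C)C)cc2C(C)C)c1.O=S(=O)([N-]S(=O)(=O)C(F)(F)F)C(F)(F)F | intermediate (not isolated)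
5 | 8-acetyl-5-methoxy-2,2-dimethylchroman-3-one | COc1ccc(C(C)=O)c2c1CC(=O)C(C)(C)O2 | intermediate
6 | 2-{[(3S)-8-acetyl-5-methoxy-2,2-dimethylchroman-3-yl]oxy}-1,3,2-benzodioxaborole | COc1ccc(C(C)=O)c2c1C[C@H](OB1Oc3ccccc3O1)C(C)(C)O2 | intermediate (not isolated)
7 | 1-[(3S)-3-hydroxy-5-methoxy-2,2-dimethyl-3,4-dihydro-2H-chromen-8-yl]ethan-1-one | COc1ccc(C(C)=O)c2c1C[C@H](O)C(C)(C)O2 | intermediate
8 | 4-hydroxybenzaldehyde | O=Cc1ccc(O)cc1 | starting material
9 | 3-hydroxy-1-[(3S)-3-hydroxy-5-methoxy-2,2-dimethyl-3,4-dihydro-2H-chromen-8-yl]-3-(4-hydroxyphenyl)propan-1-one, both epimers at the new carbinol carbon | COc1ccc(C(=O)CC(O)c2ccc(O)cc2)c2c1C[C@H](O)C(C)(C)O2 | intermediate (not isolated)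
10 | (2E)-1-[(3S)-3-hydroxy-5-methoxy-2,2-dimethyl-3,4-dihydro-2H-chromen-8-yl]-3-(4-hydroxyphenyl)prop-2-en-1-one | COc1ccc(C(=O)/C=C/c2ccc(O)cc2)c2c1C[C@H](O)C(C)(C)O2 | target

Total step count: 4. Longest linear sequence: 4 steps (1 to 3 to 5 to 7 to 10).

Steps most likely to fail

Step 2. Oxygen transfer may lose the race to direct hydroarylation of the gold-bound alkyne, or the carbene may be oxidised a second time before the arene captures it. Fallback: setting out from 3, the oxidant is left out and Ph3PAuNTf2 (2 mol %) in CH2Cl2 at rt should effect direct 6-endo-dig hydroarylation, which makes the same C4–C4a bond and gives the chromene 1-(5-methoxy-2,2-dimethyl-2H-chromen-8-yl)ethan-1-one F1. Jacobsen epoxidation of F1 with (S,S)-(salen)MnCl [salen = N,N'-bis(3,5-di-tert-butylsalicylidene)cyclohexane-1,2-diamine dianion], NaOCl and 4-phenylpyridine N-oxide in CH2Cl2 at 0 °C should give the epoxide 1-[(3S,4S)-3,4-epoxy-5-methoxy-2,2-dimethylchroman-8-yl]ethan-1-one F2. Hydrogenolysis of its benzylic C4–O bond (H2, Pd/C, EtOAc, trace Et3N, rt) should leave the (3S)-alcohol, so the fallback comes back to the route at 7 and also replaces step 3.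

Step 3. The two carbonyl groups may not be discriminated well enough, so that the C8 acetyl group is reduced alongside the C3 ketone. Fallback: setting out from 5, both carbonyl groups are reduced on purpose with the same (R)-oxazaborolidine and excess BH3·SMe2 in THF at 0 °C to the diol (3S)-8-[(1S)-1-hydroxyethyl]-5-methoxy-2,2-dimethylchroman-3-ol F3, whose benzylic configuration is of no consequence. Activated MnO2 in CH2Cl2 at rt should then re-oxidise only the electron-rich benzylic alcohol, which brings the material back to the route at 7.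

Step 4. KOH converts aldehyde 8 into its phenoxide, a poor electrophile, so the condensation may stall while the enolate of 7 is consumed in side reactions. Fallback: setting out from 7, the condensation is run under the same basic conditions with commercial 4-(methoxymethoxy)benzaldehyde, which cannot form a phenoxide, to give the protected chalcone (2E)-1-[(3S)-3-hydroxy-5-methoxy-2,2-dimethyl-3,4-dihydro-2H-chromen-8-yl]-3-[4-(methoxymethoxy)phenyl]prop-2-en-1-one F4. The methoxymethyl acetal is then cleaved with HCl in MeOH at 40 °C, which returns to the route at 10.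

Further compounds
F1 | step 2 | 1-(5-methoxy-2,2-dimethyl-2H-chromen-8-yl)ethan-1-one | COc1ccc(C(C)=O)c2c1C=CC(C)(C)O2
F2 | step 2 | 1-[(3S,4S)-3,4-epoxy-5-methoxy-2,2-dimethylchroman-8-yl]ethan-1-one | COc1ccc(C(C)=O)c2c1[C@@H]1O[C@@H]1C(C)(C)O2
F3 | step 3 | (3S)-8-[(1S)-1-hydroxyethyl]-5-methoxy-2,2-dimethylchroman-3-ol | COc1ccc([C@H](C)O)c2c1C[C@H](O)C(C)(C)O2
F4 | step 4 | (2E)-1-[(3S)-3-hydroxy-5-methoxy-2,2-dimethyl-3,4-dihydro-2H-chromen-8-yl]-3-[4-(methoxymethoxy)phenyl]prop-2-en-1-one | COc1ccc(C(=O)/C=C/c2ccc(OCOC)cc2)c2c1C[C@H](O)C(C)(C)O2
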